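**Retrosynthetic overview**
- Target ⇐ the C2,C4-diol of the bicyclic core; the last two steps are primary-selective acetylation and Yamaguchi angeloylation.
- Core (cycloheptene plus cis-fused α-methylene-γ-butyrolactone) ⇐ one cationic operation on a cyclopropane-fused δ-lactone tricycle: C5–O ionises, the ring-fusion cyclopropane bond opens (six- to seven-membered ring, C5=C6 formed) and the freed carboxylate closes onto C8.
- Tricycle ⇐ Wittig methylenation of the α-keto lactone made by intramolecular rhodium-carbenoid cyclopropanation of a diazopyruvate tethered to the tertiary C5 alcohol.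
- C5 carbinol ⇐ chelation-controlled MeMgBr addition to the syn aldol of (R)-5-methylcyclohex-2-en-1-one and 3-(silyloxy)propanal (C10 bought; C1 and C2 from the aldol).
- Ring order: cyclohexene (bought) → cyclopropane + δ-lactone (temporary, formed together) → cycloheptene + γ-lactone (formed together, while the first three rings disappear).

Assumption: (R)-5-methylcyclohex-2-en-1-one and 3-[(tert-butyldimethylsilyl)oxy]propanal are bought as catalogue compounds.
Locants are those of the target skeleton: ring C1, C5–C10; side chain C2–C4; lactone C11 (α-carbon), C12 (C=O), C13 (=CH2); methyls on C10 and C5. The β-face is the face that carries the lactone and the C1 side chain in the target; the C10 methyl is α.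

**Step 1**
Reactants: 1 (R)-5-methylcyclohex-2-en-1-one; 2 3-[(tert-butyldimethylsilyl)oxy]propanal
Product: 5 syn-aldol hydroxy enone (5R,6R,1′S), via lithium dienolate 3 (not isolated), via triisopropoxytitanium dienolate 4 (not isolated)
Conditions: LiN(iPr)2 (1.05 equiv), THF, −78 °C; ClTi(OiPr)3 (1.2 equiv), −78 to −40 °C; then 2, −78 °C; aq NH4F
Reagents that add atoms: none
Why: Kinetic α′-deprotonation gives the cross-conjugated dienolate, and the Reetz-type titanium-enolate aldol addition, which is syn-selective for cyclic enolates, takes the aldehyde onto the face anti to the adjacent C10 methyl, setting C1 (side chain trans to the methyl) and C2 (S).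

**Step 2**
Reactants: 5 syn-aldol hydroxy enone
Product: 7 tertiary/secondary diol (C5–OH β), via magnesium aldolate chelate 6 (not isolated)
Conditions: MeMgBr (3 equiv), CH2Cl2–Et2O, −78 to −40 °C; aq NH4Cl
Reagents that add atoms: methylmagnesium bromide, C[Mg]Br
Why: Chelation-controlled Grignard 1,2-addition: the C2 magnesium alkoxide chelates the C5 carbonyl with the chelate puckered onto the β-face (C2–O anti to H1), so external MeMgBr attacks the α-face and the tertiary hydroxyl ends β, cis to the side chain.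

**Step 3**
Reactants: 7 tertiary/secondary diol
Product: 8 C2-O-triethylsilyl tertiary allylic alcohol
Conditions: Et3SiCl (1.2 equiv), imidazole, DMF, 0 °C
Reagents that add atoms: chlorotriethylsilane, CC[Si](Cl)(CC)CC
Why: Silyl ether formation that is selective on steric grounds, since the secondary C2–OH reacts and the tertiary allylic C5–OH does not.

**Step 4**
Reactants: 8 C2-O-triethylsilyl tertiary allylic alcohol
Product: 11 diazopyruvate ester, via lithium alkoxide 9 (not isolated), via chlorooxalate 10 (not isolated)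
Conditions: n-BuLi (1.0 equiv), THF, −78 °C; inverse addition to (COCl)2 (4 equiv), −78 to 0 °C; evaporate; Me3SiCHN2 (2.5 equiv), MeCN–THF, 0 °C
Reagents that add atoms: oxalyl chloride, O=C(Cl)C(=O)Cl; (trimethylsilyl)diazomethane, C[Si](C)(C)C=[N+]=[N-]
Why: O-acylation of the tertiary alkoxide by excess oxalyl chloride, then Arndt–Eistert-type C-acylation of the silyl diazomethane by the acid chloride (protodesilylation by the HCl set free), gives the diazopyruvate without touching any stereocentre.

**Step 5**
Reactants: 11 diazopyruvate ester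
Product: 12 tricyclic α-keto-δ-lactone
Conditions: Rh2(OAc)4 (1 mol %), CH2Cl2, 25 °C, slow addition of 11
Reagents that add atoms: none
Why: Intramolecular rhodium-carbenoid cyclopropanation of an allylic diazo keto ester, in which the tether from the β C5–O delivers the carbene to the β-face of C6=C8 and holds the acyl arm endo, setting C6, C7 and C8 in one event.

**Step 6**
Reactants: 12 tricyclic α-keto-δ-lactone
Product: 13 tricyclic α-methylene-δ-lactone
Conditions: Ph3PCH3Br (1.5 equiv), KN(SiMe3)2 (1.4 equiv), THF, 0 °C; then 12, −78 to 0 °C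
Reagents that add atoms: methyltriphenylphosphonium bromide, C[P+](c1ccccc1)(c1ccccc1)c1ccccc1.[Br-]
Why: Wittig methylenation is selective for the ketone carbonyl over the lactone carbonyl and cannot epimerise C7, which is a non-enolisable cyclopropane carbon.

**Step 7**
Reactants: 13 tricyclic α-methylene-δ-lactone
Product: 15 bis-silyl bicyclic α-methylene-γ-lactone, via cyclopropylcarbinyl cation carboxylate 14 (not isolated)
Conditions: Sc(OTf)3 (5 mol %), (CF3)2CHOH–CH2Cl2 (1:4), −20 to 0 °C
Reagents that add atoms: none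
Why: Proposed new method: ionisation of the tertiary cyclopropylcarbinyl C5–O bond gives a cyclopropylcarbinyl cation that carries the freed carboxylate on the endo C7 arm; the carboxylate closes a five-membered lactone onto C8 anti to the breaking C6–C8 bond (inversion at C8, C7 untouched), which opens the ring-fusion bond to the cycloheptene with the C5=C6 double bond and gives the cis-fused lactone on the β-face; capture at C7 would need a three- or four-membered ring and return to C5 is unproductive, so the strain-free γ-lactone is the sink; the closest known reaction types are the Julia cyclopropylcarbinyl-to-homoallyl rearrangement and the solvolytic 2-norcaranyl to cyclohept-3-enyl ring expansion.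

**Step 8**
Reactants: 15 bis-silyl bicyclic α-methylene-γ-lactone
Product: 16 C2,C4-diol
Conditions: HF·pyridine, THF–pyridine, 0 to 23 °C
Reagents that add atoms: none
Why: Fluoride-driven cleavage of both silyl ethers under buffered conditions leaves the α-methylene lactone and the ring alkene untouched.

**Step 9**
Reactants: 16 C2,C4-diol
Product: 17 C4-monoacetate
Conditions: AcCl (1.05 equiv), 2,4,6-collidine, CH2Cl2, −78 °C
Reagents that add atoms: acetyl chloride, CC(=O)Cl
Why: Sterically controlled acylation at low temperature takes the primary C4–OH and leaves the hindered secondary C2–OH.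

**Step 10**
Reactants: 17 C4-monoacetate
Product: 18 CNP0163960.1 (target)
Conditions: angelic acid (3 equiv), 2,4,6-trichlorobenzoyl chloride (3 equiv), Et3N (6 equiv), toluene, 23 °C; then 17, 80 °C
Reagents that add atoms: angelic acid [(Z)-2-methylbut-2-enoic acid], C/C=C(/C)C(=O)O
Why: Yamaguchi esterification through the mixed anhydride without DMAP acylates the hindered C2–OH with retention at C2 and without Z-to-E isomerisation of the angelate.

**Compound list**
1 | (R)-5-methylcyclohex-2-en-1-one | O=C1C=CC[C@@H](C)C1 | starting material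
2 | 3-[(tert-butyldimethylsilyl)oxy]propanal | O=CCCO[Si](C)(C)C(C)(C)C | starting material
3 | lithium (3R)-3-methylcyclohexa-1,5-dien-1-olate (kinetic dienolate of 1) | C1=CC[C@@H](C)C=C1O[Li] | intermediate
4 | triisopropoxytitanium dienolate of 1 | C1=CC[C@@H](C)C=C1O[Ti](OC(C)C)(OC(C)C)OC(C)C | intermediate
5 | (5R,6R)-6-[(1S)-3-[(tert-butyldimethylsilyl)oxy]-1-hydroxypropyl]-5-methylcyclohex-2-en-1-one | C1=CC[C@@H](C)[C@H]([C@H](CCO[Si](C)(C)C(C)(C)C)O)C1=O | intermediate
6 | bromomagnesium alkoxide of 5 (C2–O–Mg chelated to the C5 carbonyl) | C1=CC[C@@H](C)[C@H]([C@H](CCO[Si](C)(C)C(C)(C)C)O[Mg]Br)C1=O | intermediate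
7 | (1R,5R,6R)-6-[(1S)-3-[(tert-butyldimethylsilyl)oxy]-1-hydroxypropyl]-1,5-dimethylcyclohex-2-en-1-ol | C1=CC[C@@H](C)[C@H]([C@H](CCO[Si](C)(C)C(C)(C)C)O)[C@]1(C)O | intermediate
8 | (1R,5R,6R)-6-[(1S)-3-[(tert-butyldimethylsilyl)oxy]-1-[(triethylsilyl)oxy]propyl]-1,5-dimethylcyclohex-2-en-1-ol | C1=CC[C@@H](C)[C@H]([C@H](CCO[Si](C)(C)C(C)(C)C)O[Si](CC)(CC)CC)[C@]1(C)O | intermediate
9 | lithium alkoxide of 8 | C1=CC[C@@H](C)[C@H]([C@H](CCO[Si](C)(C)C(C)(C)C)O[Si](CC)(CC)CC)[C@]1(C)O[Li] | intermediate
10 | chloro(oxo)acetate (chlorooxalate) ester of 8 | C1=CC[C@@H](C)[C@H]([C@H](CCO[Si](C)(C)C(C)(C)C)O[Si](CC)(CC)CC)[C@]1(C)OC(=O)C(Cl)=O | intermediate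
11 | 3-diazo-2-oxopropanoate (diazopyruvate) ester of 8 | C1=CC[C@@H](C)[C@H]([C@H](CCO[Si](C)(C)C(C)(C)C)O[Si](CC)(CC)CC)[C@]1(C)OC(=O)C(=O)C=[N+]=[N-] | intermediate
12 | 7-[(1S)-3-[(tert-butyldimethylsilyl)oxy]-1-[(triethylsilyl)oxy]propyl]-6,8-dimethyl-5-oxatricyclo[4.4.0.0(2,10)]decane-3,4-dione; cyclopropane (C6, C7, C8) and lactone oxygen on the β-face, C7–C11 bond endo, C10 methyl α, side chain β | O=C1C(=O)O[C@@]2(C)[C@@H]([C@H](CCO[Si](C)(C)C(C)(C)C)O[Si](CC)(CC)CC)[C@H](C)C[C@H]3[C@@H]1[C@@H]23 | intermediate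
13 | 3-methylidene analogue of 12 (5-oxatricyclo[4.4.0.0(2,10)]decan-4-one, same stereochemistry) | C=C1C(=O)O[C@@]2(C)[C@@H]([C@H](CCO[Si](C)(C)C(C)(C)C)O[Si](CC)(CC)CC)[C@H](C)C[C@H]3[C@@H]1[C@@H]23 | intermediate
14 | ring-opened ion pair from 13: C5 cyclopropylcarbinyl cation with the acrylate anion on the endo arm at C7 | C=C(C(=O)[O-])[C@@H]1[C@@H]2C[C@@H](C)[C@H]([C@H](CCO[Si](C)(C)C(C)(C)C)O[Si](CC)(CC)CC)[C+](C)[C@H]12 | intermediate
15 | (3aR,6S,7R,8aR)-6-[(1S)-3-[(tert-butyldimethylsilyl)oxy]-1-[(triethylsilyl)oxy]propyl]-5,7-dimethyl-3-methylidene-3,3a,6,7,8,8a-hexahydro-2H-cyclohepta[b]furan-2-one | C=C1C(=O)O[C@@H]2C[C@@H](C)[C@H]([C@H](CCO[Si](C)(C)C(C)(C)C)O[Si](CC)(CC)CC)C(C)=C[C@H]12 | intermediate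
16 | (3aR,6S,7R,8aR)-6-[(1S)-1,3-dihydroxypropyl]-5,7-dimethyl-3-methylidene-3,3a,6,7,8,8a-hexahydro-2H-cyclohepta[b]furan-2-one | C=C1C(=O)O[C@@H]2C[C@@H](C)[C@H]([C@H](CCO)O)C(C)=C[C@H]12 | intermediate
17 | (3S)-3-hydroxy-3-[(3aR,6S,7R,8aR)-5,7-dimethyl-3-methylidene-2-oxo-3,3a,6,7,8,8a-hexahydro-2H-cyclohepta[b]furan-6-yl]propyl acetate | C=C1C(=O)O[C@@H]2C[C@@H](C)[C@H]([C@H](CCOC(C)=O)O)C(C)=C[C@H]12 | intermediate
18 | (3aR,6S,7R,8aR)-6-[(1S)-3-acetoxy-1-{[(2Z)-2-methylbut-2-enoyl]oxy}propyl]-5,7-dimethyl-3-methylidene-3,3a,6,7,8,8a-hexahydro-2H-cyclohepta[b]furan-2-one | C=C1C(=O)O[C@@H]2C[C@@H](C)[C@H]([C@H](CCOC(C)=O)OC(=O)/C(C)=C\C)C(C)=C[C@H]12 | target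

**Step count and risks**
Total: 10 steps. Longest linear sequence: 10 steps (1 to 18); 2 enters in step 1.

The three steps most likely to fail:

Step 7 (ring expansion with lactonisation). The cation may instead open the external C6–C7 bond toward the vinyl-bearing carbon, lose a proton, or shed the triethylsilyl group. The fallback sets out from 13 and comes back at 15. Dimethylamine (THF, 0 °C) is added to the methylene lactone to give the β-amino lactone tricycle F1, so that the C7 arm is no longer a vinyl group and, once protonated, disfavours positive charge at C7. The ring expansion is run on its triflate salt (TfOH 1.1 equiv, (CF3)2CHOH–CH2Cl2, 0 °C) to give the ring-expanded amino lactone F2. MeI converts this into the quaternary ammonium iodide F3, and NaHCO3 eliminates it to restore the exocyclic methylene, giving 15.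

Step 5 (intramolecular cyclopropanation). The ester must adopt its less stable conformer to cyclise, and the tertiary allylic ester is prone to ionisation. The fallback sets out from 8 and comes back at 12, replacing the diazo ester by an ether-tethered enyne cycloisomerisation. KH and propargyl bromide give the tertiary propargyl ether F4. PtCl2 (5 mol %, toluene, 80 °C) closes the β-face cyclopropane and a cyclic enol ether in one event, giving the tricyclic enol ether F5. OsO4 (catalytic) with N-methylmorpholine N-oxide gives the hydroxy lactol F6, and Dess–Martin periodinane oxidises both carbinols to give 12.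

Step 2 (face of methyl addition; retro-aldol of the aldolate). If chelation control gives the wrong C5 epimer, the later cyclopropane forms on the wrong face. The fallback sets out from 5 and comes back at 8. The C2 hydroxyl is silylated first (Et3SiCl, imidazole) to give the β-silyloxy ketone F7. Methyl is then delivered without chelation by the bulky MeTi(OiPr)3 (from MeLi and ClTi(OiPr)3, Et2O, −30 to 0 °C), which attacks cyclohexanone-type carbonyls from the equatorial direction and gives 8 directly.

**Further compounds**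
F1 | step 7 | dimethylamine adduct of 13 (C11 bears CH2NMe2; C11 epimers) | CN(C)CC1C(=O)O[C@@]2(C)[C@@H]([C@H](CCO[Si](C)(C)C(C)(C)C)O[Si](CC)(CC)CC)[C@H](C)C[C@H]3[C@@H]1[C@@H]23
F2 | step 7 | ring-expanded amino lactone (dimethylamine adduct of 15; C11 epimers) | CN(C)CC1C(=O)O[C@@H]2C[C@@H](C)[C@H]([C@H](CCO[Si](C)(C)C(C)(C)C)O[Si](CC)(CC)CC)C(C)=C[C@H]12
F3 | step 7 | trimethylammonium iodide of F2 | C[N+](C)(C)CC1C(=O)O[C@@H]2C[C@@H](C)[C@H]([C@H](CCO[Si](C)(C)C(C)(C)C)O[Si](CC)(CC)CC)C(C)=C[C@H]12.[I-]
F4 | step 5 | propargyl ether of 8 | C1=CC[C@@H](C)[C@H]([C@H](CCO[Si](C)(C)C(C)(C)C)O[Si](CC)(CC)CC)[C@]1(C)OCC#C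
F5 | step 5 | tricyclic enol ether (5-oxatricyclo[4.4.0.0(2,10)]dec-3-ene, stereochemistry as in 12) | C1=CO[C@@]2(C)[C@@H]([C@H](CCO[Si](C)(C)C(C)(C)C)O[Si](CC)(CC)CC)[C@H](C)C[C@H]3[C@@H]1[C@@H]23
F6 | step 5 | hydroxy lactol (3,4-diol of the tricycle; C11 and C12 epimers converge) | OC1C(O)O[C@@]2(C)[C@@H]([C@H](CCO[Si](C)(C)C(C)(C)C)O[Si](CC)(CC)CC)[C@H](C)C[C@H]3[C@@H]1[C@@H]23
F7 | step 2 | triethylsilyl ether of 5 | C1=CC[C@@H](C)[C@H]([C@H](CCO[Si](C)(C)C(C)(C)C)O[Si](CC)(CC)CC)C1=O
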